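**Assumptions.** (a) The SMILES is read as (1S,2S,5R,6R)-2,6-bis(3,4-dimethoxyphenyl)-3,7-dioxabicyclo[3.3.0]octan-1-ol: the bridgehead OH, H-5, H-2 and H-6 lie on one face and both aryl groups are endo. Atom labels C1–C8 below follow this numbering (C1 = C–OH bridgehead, C5 = CH bridgehead, C2/C6 = aryl carbons, C4/C8 = CH2; ring A = C1, C5, C6, O7, C8; ring B = C1, C2, O3, C4, C5). (b) The ligand enantiomer in step 2 is chosen to give the 2R carbinol; the sense is not established for this substrate, and the first run settles the choice.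

**Retrosynthetic overview**
1. Target ⇐ cis-fused bis-hemiketal: two hydride deliveries to aryl oxocarbenium ions from the convex face set C2 and C6 last, both aryls endo.
2. Bis-hemiketal ⇐ open 1,4-diketone triol: rings A and B close together by double hemiketalisation, which also fixes C5 relative to C1; the diketone comes from a pentaol by benzylic oxidation.
3. Pentaol ⇐ hydroxylated diaroylsuccinate; the C1 carbinol, the only centre needing reagent control, comes from catalytic enantioselective hydroxylation of the symmetric dimer.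
4. Key C–C disconnection: the C1–C5 bond, made by coupling the enolate of ethyl 3,4-dimethoxybenzoylacetate with its own alpha-iodo derivative, so all 22 skeletal carbons are in place after step 1.

**Step 1**
Reactants: 1 ethyl 3-(3,4-dimethoxyphenyl)-3-oxopropanoate (2 equiv)
Product: 4 diethyl 2,3-bis(3,4-dimethoxybenzoyl)butanedioate, via sodium enolate 2 (not isolated), via alpha-iodo keto ester 3 (not isolated)
Conditions: NaH (1.0 equiv per 1), THF, 0 °C; I2 (0.5 equiv), 0 °C to rt
Reagents that add atoms: none
Why: Oxidative enolate dimerisation: half of enolate 2 is iodinated to 3, an enolonium equivalent, and the remaining enolate displaces iodide from it (SN2), joining two normally nucleophilic alpha-carbons into the bond that becomes C1–C5; both new centres are epimerisable (meso/racemic mixture) and need no control.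

**Step 2**
Reactants: 4 diethyl 2,3-bis(3,4-dimethoxybenzoyl)butanedioate
Product: 5 diethyl (2R)-2,3-bis(3,4-dimethoxybenzoyl)-2-hydroxybutanedioate (C3 epimers)
Conditions: Ni(ClO4)2·6H2O (10 mol %), 4,6-bis(4-phenyl-4,5-dihydrooxazol-2-yl)dibenzofuran (11 mol %, as the single enantiomer that gives (2R)-5), 4 Å sieves, racemic 3-phenyl-2-(phenylsulfonyl)oxaziridine (1.05 equiv), CH2Cl2, 0 °C to rt
Reagents that add atoms: 3-phenyl-2-(phenylsulfonyl)oxaziridine, O=S(=O)(N1OC1c1ccccc1)c1ccccc1
Why: Catalytic enantioselective electrophilic alpha-hydroxylation of a beta-keto ester: the divalent nickel bis(oxazoline) complex binds one keto ester unit as a two-point enolate and exposes one face to the oxaziridine, which sets the quaternary carbinol (C1 of the target) as 2R without a strong base that could trigger retro-aldol, while C3 stays epimerisable and one equivalent of oxidant keeps the reaction at mono-hydroxylation.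

**Step 3**
Reactants: 5 diethyl (2R)-2,3-bis(3,4-dimethoxybenzoyl)-2-hydroxybutanedioate
Product: 6 (2S)-1,4-bis(3,4-dimethoxyphenyl)-2,3-bis(hydroxymethyl)butane-1,2,4-triol (mixture at C1, C3, C4)
Conditions: LiAlH4 (6 equiv), THF, −78 to 0 °C; then H2O, 15% aq NaOH, H2O
Reagents that add atoms: none
Why: Exhaustive hydride reduction of both esters and both ketones; the quaternary carbinol is untouched (its descriptor changes to S only through priorities), and the uncontrolled benzylic carbinol centres are erased in step 4.

**Step 4**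
Reactants: 6 (2S)-1,4-bis(3,4-dimethoxyphenyl)-2,3-bis(hydroxymethyl)butane-1,2,4-triol
Product: 8 (1S,5S)-2,6-bis(3,4-dimethoxyphenyl)-3,7-dioxabicyclo[3.3.0]octane-1,2,6-triol (anomer mixture at C2 and C6), via diketo triol 7 (not isolated)
Conditions: DDQ (2.2 equiv), 1,4-dioxane, rt; then PPTS (5 mol %), CH2Cl2, rt, stopped at full conversion; used crude
Reagents that add atoms: none
Why: Chemoselective benzylic dehydrogenation by DDQ (hydride abstraction favoured by the dimethoxyphenyl rings) spares primary and tertiary alcohols; each aryl ketone of 7 is then captured by its gamma-hydroxyl, and only the C5 epimer that allows cis fusion can close both rings, the other draining into it by enolisation of the C6 ketone in the open form, so C5 is set relative to C1 under thermodynamic control.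

**Step 5**
Reactants: 8 (1S,5S)-2,6-bis(3,4-dimethoxyphenyl)-3,7-dioxabicyclo[3.3.0]octane-1,2,6-triol
Product: 9 (1S,2S,5R,6R)-2,6-bis(3,4-dimethoxyphenyl)-3,7-dioxabicyclo[3.3.0]octan-1-ol
Conditions: Et3SiH (6 equiv), BF3·OEt2 (3 equiv), CH2Cl2, −78 to −40 °C; aq NaHCO3 at −40 °C
Reagents that add atoms: none
Why: Double ionic hydrogenation of hemiketals: each hemiketal ionises to an aryl oxocarbenium ion that takes hydride from the convex face of the cis-fused bicycle (the face of the bridgehead OH and H), so both aryl groups end endo (C2 S, C6 R) under kinetic control at low temperature.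

**Compound list**
1 | ethyl 3-(3,4-dimethoxyphenyl)-3-oxopropanoate | CCOC(=O)CC(=O)c1ccc(OC)c(OC)c1 | starting material
2 | sodium enolate of 1 | CCOC(=O)C=C([O-])c1ccc(OC)c(OC)c1.[Na+] | intermediate
3 | ethyl 3-(3,4-dimethoxyphenyl)-2-iodo-3-oxopropanoate | CCOC(=O)C(I)C(=O)c1ccc(OC)c(OC)c1 | intermediate
4 | diethyl 2,3-bis(3,4-dimethoxybenzoyl)butanedioate (meso and racemic forms) | CCOC(=O)C(C(=O)c1ccc(OC)c(OC)c1)C(C(=O)OCC)C(=O)c1ccc(OC)c(OC)c1 | intermediate
5 | diethyl (2R)-2,3-bis(3,4-dimethoxybenzoyl)-2-hydroxybutanedioate (C3 epimers) | CCOC(=O)[C@@](C(=O)c1ccc(OC)c(OC)c1)(O)C(C(=O)OCC)C(=O)c1ccc(OC)c(OC)c1 | intermediate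
6 | (2S)-1,4-bis(3,4-dimethoxyphenyl)-2,3-bis(hydroxymethyl)butane-1,2,4-triol (mixture at C1, C3, C4) | OC[C@@](C(O)c1ccc(OC)c(OC)c1)(O)C(CO)C(O)c1ccc(OC)c(OC)c1 | intermediate
7 | (2S)-1,4-bis(3,4-dimethoxyphenyl)-2-hydroxy-2,3-bis(hydroxymethyl)butane-1,4-dione (C3 epimers) | OC[C@@](C(=O)c1ccc(OC)c(OC)c1)(O)C(CO)C(=O)c1ccc(OC)c(OC)c1 | intermediate
8 | (1S,5S)-2,6-bis(3,4-dimethoxyphenyl)-3,7-dioxabicyclo[3.3.0]octane-1,2,6-triol (cis-fused, anomer mixture) | COc1ccc(C2(O)OC[C@@]3(O)[C@@H]2COC3(O)c2ccc(OC)c(OC)c2)cc1OC | intermediate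
9 | (1S,2S,5R,6R)-2,6-bis(3,4-dimethoxyphenyl)-3,7-dioxabicyclo[3.3.0]octan-1-ol | COc1ccc([C@@H]2OC[C@@]3(O)[C@@H]2CO[C@H]3c2ccc(OC)c(OC)c2)cc1OC | target

**Totals.** 5 steps; longest linear sequence 5 steps.

**Steps most likely to fail**

Step 2 (highest risk). The alpha-carbon is hindered and branched, the substrate carries a second keto ester that can also bind the metal, and enantioselectivity on this substrate class is untested. The fallback sets out from 1 and comes back at 5, bypassing 4. One portion of 1 is oxidised with Dess–Martin periodinane and pyridine in CH2Cl2 to the vicinal tricarbonyl ethyl 3-(3,4-dimethoxyphenyl)-2,3-dioxopropanoate F1. A second portion of 1 is then added, as its enol, to the central ketone of F1 with Cu(OSO2CF3)2 and 2,2'-(propane-2,2-diyl)bis(4-tert-butyl-4,5-dihydrooxazole) (10 mol % each, using the ligand enantiomer found to give (2R)-5) in CH2Cl2 at −20 °C; the divalent copper complex chelates the keto ester of F1 and blocks one face. This aldol addition gives 5 directly, so the carbinol is created in the C–C bond-forming event instead of by oxidising a hindered enolate.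

Step 5. The endo,endo product is the least stable isomer, so warming or prolonged acid could epimerise the benzylic ethers, over-reduce them, or dehydrate 8 towards a furan; the hydroxyl next to C2 might also erode facial selectivity. The fallback sets out from 8 and comes back at 9. Compound 8 is treated with PhSH and BF3·OEt2 in CH2Cl2 at −78 °C (thiol traps the cations much faster than silane) to give 2,6-bis(3,4-dimethoxyphenyl)-2,6-bis(phenylsulfanyl)-3,7-dioxabicyclo[3.3.0]octan-1-ol F4. Bu3SnH and AIBN in toluene at 80 °C then replace both C–S bonds by C–H through alpha-alkoxybenzyl radicals, which take hydrogen on the convex face under neutral conditions, giving 9.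

Step 4. DDQ could fail to discriminate, or the acid formed could cyclise the benzylic alcohols directly to the unwanted exo ethers; the C5 funnel through 7 also needs mild acid, which risks furan formation. The fallback sets out from 6 and comes back at 8. The two primary hydroxyls of 6 are silylated (TBSCl, imidazole, DMF, 0 °C) to (2S)-2,3-bis({[tert-butyl(dimethyl)silyl]oxy}methyl)-1,4-bis(3,4-dimethoxyphenyl)butane-1,2,4-triol F2. The two benzylic carbinols are oxidised with Dess–Martin periodinane and NaHCO3 in CH2Cl2 to (2S)-2,3-bis({[tert-butyl(dimethyl)silyl]oxy}methyl)-1,4-bis(3,4-dimethoxyphenyl)-2-hydroxybutane-1,4-dione F3. HF·pyridine in THF at 0 °C then frees the primary alcohols to give 7, which closes to 8.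

**Further compounds**
F1 | step 2 | ethyl 3-(3,4-dimethoxyphenyl)-2,3-dioxopropanoate | CCOC(=O)C(=O)C(=O)c1ccc(OC)c(OC)c1
F2 | step 4 | (2S)-2,3-bis({[tert-butyl(dimethyl)silyl]oxy}methyl)-1,4-bis(3,4-dimethoxyphenyl)butane-1,2,4-triol | CC(C)(C)[Si](C)(C)OC[C@@](C(O)c1ccc(OC)c(OC)c1)(O)C(CO[Si](C)(C)C(C)(C)C)C(O)c1ccc(OC)c(OC)c1
F3 | step 4 | (2S)-2,3-bis({[tert-butyl(dimethyl)silyl]oxy}methyl)-1,4-bis(3,4-dimethoxyphenyl)-2-hydroxybutane-1,4-dione | CC(C)(C)[Si](C)(C)OC[C@@](C(=O)c1ccc(OC)c(OC)c1)(O)C(CO[Si](C)(C)C(C)(C)C)C(=O)c1ccc(OC)c(OC)c1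
F4 | step 5 | 2,6-bis(3,4-dimethoxyphenyl)-2,6-bis(phenylsulfanyl)-3,7-dioxabicyclo[3.3.0]octan-1-ol (bridgeheads as in 8, mixture at C2 and C6) | COc1ccc(C2(Sc3ccccc3)OC[C@@]3(O)[C@@H]2COC3(Sc2ccccc2)c2ccc(OC)c(OC)c2)cc1OC
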